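The ratio of reagent to starting material is 2.00 in oak and larch, 2.73 in the south run and 4.00 in the south-east run. Starting material is the limiting reagent in each, so I subtract: c(reagent) minus c(starting material) at the charge is 0.300 M in oak and larch. This difference, the reagent surplus, is what I expect to stand in the flask once the fast stage is over, and it is what I freeze.

| flask | starting material | reagent | protic impurity | remark | time |
|---|---|---|---|---|---|
| south-east | 0.15 M | 0.60 M | 0.030 M | run made earlier |  |
| south | 0.22 M | 0.60 M | 0.030 M | run made earlier |  |
| oak | 0.30 M | 0.600 M | 0.0300 M |  | 10 min |
| larch | 0.30 M | 0.600 M | 0.0300 M |  | 25 min |

- south-east (time / min: target / %, starting material / %): 0.667: 23, 4; 1.33: 19, 0; 2.50: 17, 0; 4.00: 10, 0; 8.00: 9, 0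
- south (time / min: target / %, starting material / %): 0.667: 25, 0; 1.33: 20, 4; 2.50: 19, 1; 4.00: 16, 0; 8.00: 10, 1

(each reading ± 2 percentage points)

- which of the two there is more of at the end, oak (target / isomer of the product)
- which of the two there is more of at the end, larch (target / isomer of the product)
- final target, as a percentage of the starting material charged, in oak
- final target, as a percentage of the starting material charged, in larch

- the numbers in the tables scatter with a standard deviation of 2 percentage points
- steps thought possible: starting material + reagent -> isomer of the product; starting material + reagent -> second isomer; starting material + protic impurity -> quenched substrate; reagent + target -> over-reaction product; starting material + reagent -> target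

In the first instants, starting material reads 4 % at 0.667 min in the south-east run, a loss of about 4.83 min⁻¹. Between the first and last readings, I read the decay of target as 0.128 min⁻¹ there and 0.125 min⁻¹ in the south run, so the stages separate, the loss being far faster.

Running those decays back to zero time, I read 26.1 % as target's share, about a quarter of the starting material.

In the middle stage, target dies away as a pseudo-first-order decay. Dividing each decay by its run's surplus gives 0.284 M⁻¹ min⁻¹ and 0.329 M⁻¹ min⁻¹, and I take the mean, 0.307 M⁻¹ min⁻¹. In oak, by the share I read, the decay of target takes reagent from the surplus down to about 0.222 M, so I count freezing it as fair, and the same freezing went into the reading of that constant. The decay in oak and larch is then 0.0920 min⁻¹.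

At the end I reckon 10.4 % target in oak and 2.62 % in larch. The isomer of the product was not measured, but an equal split of the remainder among it, the second isomer and the quenched substrate gives 24.6 %, which is more than target in oak and in larch, so I expect more isomer in both flasks.

The forecast, higher than my reckoning, says 12.5 % for oak and 4.3 % for larch, with the isomer ahead in both, since “the isomer is not consumed, so it probably exceeds the target in both runs”. The flask gives 9.15 % target in oak and 2.31 % in larch, against 61.6 % and 61.6 % of the isomer of the product. Reagent in oak stands at 0.253 M at 10.0 min, less than the surplus and more than my reckoned 0.222 M.

    starting material + reagent → isomer of the product (k = 0.867 M⁻¹ s⁻¹)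
    starting material + reagent → second isomer (k = 0.161 M⁻¹ s⁻¹)
    starting material + protic impurity → quenched substrate (k = 0.222 M⁻¹ s⁻¹)
    reagent + target → over-reaction product (k = 0.00637 M⁻¹ s⁻¹)
    starting material + reagent → target (k = 0.365 M⁻¹ s⁻¹)

A neighbour of larch is charged with 0.75 M of starting material, and its surplus is −0.150 M, below zero, so here reagent is the limiting one. Reagent covers 80.0 % of the starting material, and target's share of that is 20.9 %. The uncovered 20.0 %, less the 4.00 % that stands as quenched substrate, leaves 16.0 % of starting material. At 25.0 min that flask holds 0 % of its reagent, 16.1 % starting material, 20.8 % target and 0.0998 % over-reaction product.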